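Ring A is made from a four-membered ring. Thermal benzannulation of 3-ethoxycyclobutenone with an (R)-configured triisopropylsilyloxyalkyne that already carries the protected 2-hydroxy-3-methylbut-3-enyl chain forms C8–C8a and C6–C7 in one operation. It exploits the phloroglucinol pattern of ring A, in which C8 lies between the oxygen-bearing C7 and C8a and para to C5: the chain arrives on C8 and only the C8a oxygen is left free. That hydroxyl directs formylation to C4a and becomes O1 when ring C is closed with a ring B prenyl ketone by aldol addition, oxidation and cyclodehydration. O5 de-ethylation and fluoride desilylation finish the synthesis.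

Key step: step 4

Assumption: the phosphoric-acid-catalysed allenylboration of methacrolein is taken to follow the facial sense expected for aromatic aldehydes (R acid giving R alcohol); the configuration of the homopropargylic alcohol is to be checked by Mosher ester analysis and the antipodal catalyst used if the sense is reversed.

Abbreviations: TBS = tert-butyldimethylsilyl, TIPS = triisopropylsilyl, TRIP = 3,3'-bis(2,4,6-triisopropylphenyl)-1,1'-binaphthyl-2,2'-diyl hydrogen phosphate, PPTS = pyridinium p-toluenesulfonate.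

Step 1
Reactants: 1 methacrolein; 2 allenylboronic acid pinacol ester
Product: 4 (R)-2-methylhex-1-en-5-yn-3-ol, via pinacol borate 3 (not isolated)
Conditions: (R)-TRIP (5 mol %), 4 Å MS, toluene, −20 °C; H2O work-up
Reagents that add atoms: none
Why: Chiral-phosphoric-acid-catalysed allenylboration of an aldehyde (asymmetric propargylation, SE2' through a closed six-membered chair in which the acid hydrogen-bonds to a boronate oxygen and to the formyl hydrogen) should give only the homopropargylic alcohol, and the catalyst alone sets the new carbinol centre, R being expected from the (R)-acid.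

Step 2
Reactants: 4 (R)-2-methylhex-1-en-5-yn-3-ol
Product: 5 (R)-3-(tert-butyldimethylsilyloxy)-2-methylhex-1-en-5-yne
Conditions: TBSCl, imidazole, DMF, rt
Reagents that add atoms: tert-butyldimethylsilyl chloride, CC(C)(C)[Si](C)(C)Cl
Why: Standard imidazole-promoted silylation of a secondary alcohol, which touches neither the stereocentre nor the terminal alkyne.

Step 3
Reactants: 5 (R)-3-(tert-butyldimethylsilyloxy)-2-methylhex-1-en-5-yne
Product: 8 (R)-3-(tert-butyldimethylsilyloxy)-2-methyl-6-(triisopropylsilyloxy)hex-1-en-5-yne, via lithium acetylide 6 (not isolated), via lithium ynolate 7 (not isolated)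
Conditions: n-BuLi, THF, −78 °C; t-BuOOLi (from t-BuOOH and LiN(SiMe3)2, THF, −78 °C), −78 → 0 °C; TIPSOTf, −78 → 0 °C
Reagents that add atoms: tert-butyl hydroperoxide, CC(C)(C)OO; triisopropylsilyl trifluoromethanesulfonate, CC(C)[Si](OS(=O)(=O)C(F)(F)F)(C(C)C)C(C)C
Why: Oxidation of a lithium acetylide by the electrophilic oxygen of lithium tert-butyl peroxide gives the lithium ynolate, which the bulky silyl triflate traps on oxygen to give an isolable silyl ynol ether (the established acetylide-to-siloxyalkyne sequence), while the alkyl silyl ether and the non-acidic carbinol centre are unaffected.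

Step 4
Reactants: 8 (R)-3-(tert-butyldimethylsilyloxy)-2-methyl-6-(triisopropylsilyloxy)hex-1-en-5-yne; 9 3-ethoxycyclobut-2-en-1-one
Product: 14 2-[(R)-2-(tert-butyldimethylsilyloxy)-3-methylbut-3-enyl]-5-ethoxy-3-(triisopropylsilyloxy)phenol, via (1-ethoxyvinyl)ketene 10 (not isolated), via vinylcyclobutenone 11 (not isolated), via dienylketene 12 (not isolated), via cyclohexadienone 13 (not isolated)
Conditions: 9 (1.5 equiv) added slowly to 8, toluene, 110 °C, sealed vessel, Ar
Reagents that add atoms: none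
Why: Thermal four-electron electrocyclic opening of 9 gives (1-ethoxyvinyl)ketene 10 (the ethoxy group sits on the vinyl carbon attached to the ketene), which the electron-rich alkyne 8 captures in a [2+2] cycloaddition, its carbon remote from oxygen bonding to the ketene carbonyl carbon (C8–C8a) and its oxygen-bearing carbon to the ketene alpha carbon (C7–C6), to give vinylcyclobutenone 11. A second four-electron opening of 11 gives dienylketene 12, and ring A closes by thermal disrotatory six-electron electrocyclisation between the ketene carbon and the terminal methylene (re-forming the C4a–C8a bond that the first opening broke), after which cyclohexadienone 13 tautomerises to phenol 14. The closest known reaction type is the Danheiser benzannulation of cyclobutenones with trialkylsilyloxyalkynes, which gives resorcinol monosilyl ethers. No stereocentre is created, and the side-chain carbinol centre is remote from every reacting atom and is carried through unchanged under these neutral conditions. The step needs head-to-tail regioselectivity in the [2+2] event and chemoselectivity for the alkyne over the isopropenyl group; the first is secured by the polarisation of the siloxyalkyne toward the electrophilic ketene carbonyl carbon and the second by the far higher reactivity of an ynol ether than of an unactivated alkene toward ketenes. The chain therefore lies between the new hydroxyl and the silyloxy group with ethoxy para to it, and slow addition of 9 keeps the ketene concentration low so that the product phenol is not acylated.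

Step 5
Reactants: 14 2-[(R)-2-(tert-butyldimethylsilyloxy)-3-methylbut-3-enyl]-5-ethoxy-3-(triisopropylsilyloxy)phenol
Product: 15 3-[(R)-2-(tert-butyldimethylsilyloxy)-3-methylbut-3-enyl]-6-ethoxy-2-hydroxy-4-(triisopropylsilyloxy)benzaldehyde
Conditions: MgCl2, Et3N, (CH2O)n, MeCN, 80 °C; aq. citric acid work-up
Reagents that add atoms: paraformaldehyde (formaldehyde source), C=O
Why: Magnesium-mediated ortho-formylation of a phenol (Casnati–Skattebøl reaction) delivers formaldehyde within the magnesium phenoxide chelate to the only free position ortho to the hydroxyl, the carbon between OH and OEt (the future C4a), and a second formaldehyde oxidises the benzylic alkoxide by hydride transfer, so the carbon between the two ethers (the future C6) is not touched.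

Step 6
Reactants: 16 2,4-dihydroxyacetophenone
Product: 17 1-[2,4-bis(triisopropylsilyloxy)phenyl]ethanone
Conditions: TIPSCl (2.4 equiv), imidazole, DMAP (cat.), DMF, 50 °C
Reagents that add atoms: triisopropylsilyl chloride, CC(C)[Si](Cl)(C(C)C)C(C)C
Why: Imidazole/DMAP-promoted silylation of both phenols, the bulky triisopropylsilyl group being chosen because it resists amide bases and enolates, is slow to migrate between oxygens and falls to fluoride at the end together with the other silyl ethers.

Step 7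
Reactants: 17 1-[2,4-bis(triisopropylsilyloxy)phenyl]ethanone; 18 prenyl bromide
Product: 20 1-[2,4-bis(triisopropylsilyloxy)phenyl]-5-methylhex-4-en-1-one, via lithium enolate 19 (not isolated)
Conditions: LiN(i-Pr)2 (1.05 equiv), THF, −78 °C; 18 (0.95 equiv), −78 → −20 °C
Reagents that add atoms: none
Why: Kinetic lithium enolate alkylation (SN2) of a methyl ketone at the unhindered primary carbon of a reactive allylic bromide, a slight deficit of bromide limiting double alkylation.

Step 8
Reactants: 15 3-[(R)-2-(tert-butyldimethylsilyloxy)-3-methylbut-3-enyl]-6-ethoxy-2-hydroxy-4-(triisopropylsilyloxy)benzaldehyde; 20 1-[2,4-bis(triisopropylsilyloxy)phenyl]-5-methylhex-4-en-1-one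
Product: 23 beta-hydroxy ketone aldol adduct (diastereomer mixture at the two new centres), via lithium phenoxide 21 (not isolated), via lithium enolate 22 (not isolated)
Conditions: 20 (1.6 equiv), LiN(i-Pr)2 (1.5 equiv), THF, −78 °C; 15 pre-treated with LiN(SiMe3)2 (1.05 equiv), THF, −78 °C, added by cannula; −78 → −40 °C; AcOH, −78 °C
Reagents that add atoms: none
Why: Crossed aldol addition of a preformed lithium ketone enolate to a salicylaldehyde whose phenol is masked in the flask as its lithium phenoxide should form the C3–C4 bond, and the two new stereocentres are left uncontrolled on purpose because both become sp2 carbons in step 9.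

Step 9
Reactants: 23 beta-hydroxy ketone aldol adduct
Product: 25 2-[2,4-bis(triisopropylsilyloxy)phenyl]-8-[(R)-2-(tert-butyldimethylsilyloxy)-3-methylbut-3-enyl]-5-ethoxy-3-(3-methylbut-2-enyl)-7-(triisopropylsilyloxy)-4H-chromen-4-one, via diketone 24 (not isolated)
Conditions: MnO2 (activated, 20 equiv), CH2Cl2, rt; filter; PPTS (20 mol %), 4 Å MS, toluene, 70 °C
Reagents that add atoms: none
Why: MnO2 should oxidise the electron-rich benzylic alcohol selectively to the 1,3-diketone without touching the alkenes, and mild acid then closes ring C by 6-exo-trig addition of the C8a hydroxyl to the ring B ketone and dehydration of the hemiketal (the cyclodehydration that ends a Baker–Venkataraman flavone synthesis), the only free phenol being the one that becomes O1.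

Step 10
Reactants: 25 5-ethoxy flavone from step 9
Product: 26 2-[2,4-bis(triisopropylsilyloxy)phenyl]-8-[(R)-2-(tert-butyldimethylsilyloxy)-3-methylbut-3-enyl]-5-hydroxy-3-(3-methylbut-2-enyl)-7-(triisopropylsilyloxy)-4H-chromen-4-one
Conditions: MgI2·OEt2 (4 equiv), toluene–THF, 80 °C; H2O
Reagents that add atoms: none
Why: Chelation-assisted ether cleavage, in which MgI2 binds between the C4 carbonyl and the peri O5 oxygen and iodide removes the ethyl group by SN2, a mode established for 5-alkoxyflavones and ortho-alkoxyaryl ketones, while the silyl ethers, which have no neighbouring carbonyl, are not activated.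

Step 11
Reactants: 26 5-hydroxy flavone from step 10
Product: 27 2-(2,4-dihydroxyphenyl)-5,7-dihydroxy-8-[(R)-2-hydroxy-3-methylbut-3-enyl]-3-(3-methylbut-2-enyl)-4H-chromen-4-one (target)
Conditions: Bu4NF (6 equiv), THF, 0 °C → rt; AcOH
Reagents that add atoms: none
Why: Fluoride-mediated cleavage of the three aryl triisopropylsilyl ethers and the secondary tert-butyldimethylsilyl ether under non-acidic conditions, which avoids acid-induced cyclisation of the prenyl group onto the 2'-hydroxyl or ionisation of the allylic alcohol and leaves the R carbinol centre untouched.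

Compound list
1 | methacrolein (2-methylprop-2-enal) | C=C(C)C=O | starting material
2 | allenylboronic acid pinacol ester (4,4,5,5-tetramethyl-2-(propa-1,2-dien-1-yl)-1,3,2-dioxaborolane) | C=C=CB1OC(C)(C)C(C)(C)O1 | starting material
3 | (R)-4,4,5,5-tetramethyl-2-[(2-methylhex-1-en-5-yn-3-yl)oxy]-1,3,2-dioxaborolane (pinacol borate of 4) | C=C(C)[C@H](OB1OC(C)(C)C(C)(C)O1)CC#C | intermediate
4 | (R)-2-methylhex-1-en-5-yn-3-ol | C=C(C)[C@H](O)CC#C | intermediate
5 | (R)-3-(tert-butyldimethylsilyloxy)-2-methylhex-1-en-5-yne | C=C(C)[C@H](O[Si](C)(C)C(C)(C)C)CC#C | intermediate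
6 | lithium acetylide of 5 | C=C(C)[C@H](O[Si](C)(C)C(C)(C)C)CC#[C-].[Li+] | intermediate
7 | lithium (R)-4-(tert-butyldimethylsilyloxy)-5-methylhex-5-en-1-yn-1-olate (lithium ynolate) | C=C(C)[C@H](O[Si](C)(C)C(C)(C)C)CC#C[O-].[Li+] | intermediate
8 | (R)-3-(tert-butyldimethylsilyloxy)-2-methyl-6-(triisopropylsilyloxy)hex-1-en-5-yne | C=C(C)[C@H](O[Si](C)(C)C(C)(C)C)CC#CO[Si](C(C)C)(C(C)C)C(C)C | intermediate
9 | 3-ethoxycyclobut-2-en-1-one | CCOC1=CC(=O)C1 | starting material
10 | (1-ethoxyvinyl)ketene (3-ethoxybuta-1,3-dien-1-one) | C=C(OCC)C=C=O | intermediate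
11 | 2-[(R)-2-(tert-butyldimethylsilyloxy)-3-methylbut-3-enyl]-4-(1-ethoxyvinyl)-3-(triisopropylsilyloxy)cyclobut-2-en-1-one (both C4 epimers) | C=C(C)[C@H](O[Si](C)(C)C(C)(C)C)CC1=C(O[Si](C(C)C)(C(C)C)C(C)C)C(C(=C)OCC)C1=O | intermediate
12 | (3E)-2-[(R)-2-(tert-butyldimethylsilyloxy)-3-methylbut-3-enyl]-5-ethoxy-3-(triisopropylsilyloxy)hexa-1,3,5-trien-1-one (dienylketene, ketene carbon and ethoxyvinyl group cis) | C=C(C)[C@H](O[Si](C)(C)C(C)(C)C)CC(=C=O)/C(O[Si](C(C)C)(C(C)C)C(C)C)=C\C(=C)OCC | intermediate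
13 | 2-[(R)-2-(tert-butyldimethylsilyloxy)-3-methylbut-3-enyl]-5-ethoxy-3-(triisopropylsilyloxy)cyclohexa-2,4-dien-1-one | C=C(C)[C@H](O[Si](C)(C)C(C)(C)C)CC1=C(O[Si](C(C)C)(C(C)C)C(C)C)C=C(OCC)CC1=O | intermediate
14 | 2-[(R)-2-(tert-butyldimethylsilyloxy)-3-methylbut-3-enyl]-5-ethoxy-3-(triisopropylsilyloxy)phenol | C=C(C)[C@H](O[Si](C)(C)C(C)(C)C)Cc1c(O)cc(OCC)cc1O[Si](C(C)C)(C(C)C)C(C)C | intermediate
15 | 3-[(R)-2-(tert-butyldimethylsilyloxy)-3-methylbut-3-enyl]-6-ethoxy-2-hydroxy-4-(triisopropylsilyloxy)benzaldehyde | C=C(C)[C@H](O[Si](C)(C)C(C)(C)C)Cc1c(O)c(C=O)c(OCC)cc1O[Si](C(C)C)(C(C)C)C(C)C | intermediate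
16 | 2,4-dihydroxyacetophenone | CC(=O)c1ccc(O)cc1O | starting material
17 | 1-[2,4-bis(triisopropylsilyloxy)phenyl]ethanone | CC(=O)c1ccc(O[Si](C(C)C)(C(C)C)C(C)C)cc1O[Si](C(C)C)(C(C)C)C(C)C | intermediate
18 | prenyl bromide (1-bromo-3-methylbut-2-ene) | CC(C)=CCBr | starting material
19 | lithium enolate of 17 | C=C([O-])c1ccc(O[Si](C(C)C)(C(C)C)C(C)C)cc1O[Si](C(C)C)(C(C)C)C(C)C.[Li+] | intermediate
20 | 1-[2,4-bis(triisopropylsilyloxy)phenyl]-5-methylhex-4-en-1-one | CC(C)=CCCC(=O)c1ccc(O[Si](C(C)C)(C(C)C)C(C)C)cc1O[Si](C(C)C)(C(C)C)C(C)C | intermediate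
21 | lithium phenoxide of 15 | C=C(C)[C@H](O[Si](C)(C)C(C)(C)C)Cc1c([O-])c(C=O)c(OCC)cc1O[Si](C(C)C)(C(C)C)C(C)C.[Li+] | intermediate
22 | lithium (Z)-enolate of 20 | CC(C)=CC/C=C(\[O-])c1ccc(O[Si](C(C)C)(C(C)C)C(C)C)cc1O[Si](C(C)C)(C(C)C)C(C)C.[Li+] | intermediate
23 | 1-[2,4-bis(triisopropylsilyloxy)phenyl]-2-{[3-[(R)-2-(tert-butyldimethylsilyloxy)-3-methylbut-3-enyl]-6-ethoxy-2-hydroxy-4-(triisopropylsilyloxy)phenyl](hydroxy)methyl}-5-methylhex-4-en-1-one (diastereomer mixture at the two new centres, side chain R) | C=C(C)[C@H](O[Si](C)(C)C(C)(C)C)Cc1c(O)c(C(O)C(CC=C(C)C)C(=O)c2ccc(O[Si](C(C)C)(C(C)C)C(C)C)cc2O[Si](C(C)C)(C(C)C)C(C)C)c(OCC)cc1O[Si](C(C)C)(C(C)C)C(C)C | intermediate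
24 | 1-[2,4-bis(triisopropylsilyloxy)phenyl]-3-[3-[(R)-2-(tert-butyldimethylsilyloxy)-3-methylbut-3-enyl]-6-ethoxy-2-hydroxy-4-(triisopropylsilyloxy)phenyl]-2-(3-methylbut-2-enyl)propane-1,3-dione | C=C(C)[C@H](O[Si](C)(C)C(C)(C)C)Cc1c(O)c(C(=O)C(CC=C(C)C)C(=O)c2ccc(O[Si](C(C)C)(C(C)C)C(C)C)cc2O[Si](C(C)C)(C(C)C)C(C)C)c(OCC)cc1O[Si](C(C)C)(C(C)C)C(C)C | intermediate
25 | 2-[2,4-bis(triisopropylsilyloxy)phenyl]-8-[(R)-2-(tert-butyldimethylsilyloxy)-3-methylbut-3-enyl]-5-ethoxy-3-(3-methylbut-2-enyl)-7-(triisopropylsilyloxy)-4H-chromen-4-one | C=C(C)[C@H](O[Si](C)(C)C(C)(C)C)Cc1c(O[Si](C(C)C)(C(C)C)C(C)C)cc(OCC)c2c(=O)c(CC=C(C)C)c(-c3ccc(O[Si](C(C)C)(C(C)C)C(C)C)cc3O[Si](C(C)C)(C(C)C)C(C)C)oc12 | intermediate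
26 | 2-[2,4-bis(triisopropylsilyloxy)phenyl]-8-[(R)-2-(tert-butyldimethylsilyloxy)-3-methylbut-3-enyl]-5-hydroxy-3-(3-methylbut-2-enyl)-7-(triisopropylsilyloxy)-4H-chromen-4-one | C=C(C)[C@H](O[Si](C)(C)C(C)(C)C)Cc1c(O[Si](C(C)C)(C(C)C)C(C)C)cc(O)c2c(=O)c(CC=C(C)C)c(-c3ccc(O[Si](C(C)C)(C(C)C)C(C)C)cc3O[Si](C(C)C)(C(C)C)C(C)C)oc12 | intermediate
27 | 2-(2,4-dihydroxyphenyl)-5,7-dihydroxy-8-[(R)-2-hydroxy-3-methylbut-3-enyl]-3-(3-methylbut-2-enyl)-4H-chromen-4-one | C=C(C)[C@H](O)Cc1c(O)cc(O)c2c(=O)c(CC=C(C)C)c(-c3ccc(O)cc3O)oc12 | target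

Total step count: 11. Longest linear sequence: 9 steps (steps 1–5 and 8–11). The ring B ketone 20 is made in 2 steps (6 and 7) and joins at step 8.

Steps most likely to fail

First, step 4. The donor-substituted cyclobutenone may open too slowly, so that the siloxyalkyne degrades on prolonged heating or the product phenol is acylated by ketene before conversion is complete. The fallback sets out from 8 and comes back to the route at 14. It generates the same ketene 10 at or below room temperature from an acyclic source. Commercial ethyl (E)-3-ethoxybut-2-enoate would be saponified (NaOH, aqueous EtOH) to (E)-3-ethoxybut-2-enoic acid F1 and converted with oxalyl chloride and catalytic DMF into (E)-3-ethoxybut-2-enoyl chloride F2. Slow addition of F2 to 8 and Et3N in CH2Cl2 (0 °C → rt) should effect 1,4-dehydrochlorination and [2+2] capture to vinylcyclobutenone 11, which is then warmed in toluene at 80 °C to give 14.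

Second, step 8. The phenoxide-bearing, trioxygenated aldehyde may be too weak an electrophile, and the adduct may revert by retro-aldol cleavage or lose its benzylic hydroxyl on work-up. The fallback sets out from 15 and comes back at 24. The phenol would be masked with allyl bromide and K2CO3 in acetone as 2-allyloxy-3-[(R)-2-(tert-butyldimethylsilyloxy)-3-methylbut-3-enyl]-6-ethoxy-4-(triisopropylsilyloxy)benzaldehyde F3. Aldol addition of enolate 22 would give the allyl-protected aldol adduct F4, and Dess–Martin periodinane with NaHCO3 (no free phenol is present) the allyl-protected diketone F5. Pd(PPh3)4 (zerovalent palladium) with morpholine in THF then removes the allyl group to give 24, which is cyclised with PPTS as in the second half of step 9.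

Third, step 10. Iodide attack at the ethyl carbon may be slower than loss of silyl ethers or Lewis-acid-induced cyclisation of the prenyl group onto a neighbouring oxygen. The fallback sets out from 9 and comes back at 27; it removes the need for the step by placing a silyl group on O5 from the start.
- Hydrolysis of 9 (aqueous HCl) would give cyclobutane-1,3-dione F6, and TIPSOTf with Et3N in CH2Cl2 at −78 °C the vinylogous silyl ester 3-(triisopropylsilyloxy)cyclobut-2-en-1-one F7.
- Benzannulation of F7 with 8 under the conditions of step 4 would give 2-[(R)-2-(tert-butyldimethylsilyloxy)-3-methylbut-3-enyl]-3,5-bis(triisopropylsilyloxy)phenol F8.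
- Formylation as in step 5 would give the 6-silyloxy salicylaldehyde F9, aldol addition of 22 as in step 8 the aldol adduct F10, and MnO2 then PPTS as in step 9 the 5,7,2',4'-tetrakis(triisopropylsilyloxy) flavone F12 by way of the diketone F11 (not isolated).
- Bu4NF under the conditions of step 11 then frees all five oxygens of F12 at once to give 27.

Further compounds
F1 | step 4 | (E)-3-ethoxybut-2-enoic acid | CCO/C(C)=C/C(=O)O
F2 | step 4 | (E)-3-ethoxybut-2-enoyl chloride | CCO/C(C)=C/C(=O)Cl
F3 | step 8 | 2-allyloxy-3-[(R)-2-(tert-butyldimethylsilyloxy)-3-methylbut-3-enyl]-6-ethoxy-4-(triisopropylsilyloxy)benzaldehyde | C=C(C)[C@H](O[Si](C)(C)C(C)(C)C)Cc1c(OCC=C)c(C=O)c(OCC)cc1O[Si](C(C)C)(C(C)C)C(C)C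
F4 | step 8 | allyl-protected aldol adduct (2-O-allyl ether of 23, diastereomer mixture at the two new centres) | C=C(C)[C@H](O[Si](C)(C)C(C)(C)C)Cc1c(OCC=C)c(C(O)C(CC=C(C)C)C(=O)c2ccc(O[Si](C(C)C)(C(C)C)C(C)C)cc2O[Si](C(C)C)(C(C)C)C(C)C)c(OCC)cc1O[Si](C(C)C)(C(C)C)C(C)C
F5 | step 8 | allyl-protected diketone (2-O-allyl ether of 24) | C=C(C)[C@H](O[Si](C)(C)C(C)(C)C)Cc1c(OCC=C)c(C(=O)C(CC=C(C)C)C(=O)c2ccc(O[Si](C(C)C)(C(C)C)C(C)C)cc2O[Si](C(C)C)(C(C)C)C(C)C)c(OCC)cc1O[Si](C(C)C)(C(C)C)C(C)C
F6 | step 10 | cyclobutane-1,3-dione | O=C1CC(=O)C1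
F7 | step 10 | 3-(triisopropylsilyloxy)cyclobut-2-en-1-one | CC(C)[Si](OC1=CC(=O)C1)(C(C)C)C(C)C
F8 | step 10 | 2-[(R)-2-(tert-butyldimethylsilyloxy)-3-methylbut-3-enyl]-3,5-bis(triisopropylsilyloxy)phenol | C=C(C)[C@H](O[Si](C)(C)C(C)(C)C)Cc1c(O)cc(O[Si](C(C)C)(C(C)C)C(C)C)cc1O[Si](C(C)C)(C(C)C)C(C)C
F9 | step 10 | 3-[(R)-2-(tert-butyldimethylsilyloxy)-3-methylbut-3-enyl]-2-hydroxy-4,6-bis(triisopropylsilyloxy)benzaldehyde | C=C(C)[C@H](O[Si](C)(C)C(C)(C)C)Cc1c(O)c(C=O)c(O[Si](C(C)C)(C(C)C)C(C)C)cc1O[Si](C(C)C)(C(C)C)C(C)C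
F10 | step 10 | aldol adduct of F9 with 22 (diastereomer mixture at the two new centres) | C=C(C)[C@H](O[Si](C)(C)C(C)(C)C)Cc1c(O)c(C(O)C(CC=C(C)C)C(=O)c2ccc(O[Si](C(C)C)(C(C)C)C(C)C)cc2O[Si](C(C)C)(C(C)C)C(C)C)c(O[Si](C(C)C)(C(C)C)C(C)C)cc1O[Si](C(C)C)(C(C)C)C(C)C
F11 | step 10 | 1,3-diketone from oxidation of F10 | C=C(C)[C@H](O[Si](C)(C)C(C)(C)C)Cc1c(O)c(C(=O)C(CC=C(C)C)C(=O)c2ccc(O[Si](C(C)C)(C(C)C)C(C)C)cc2O[Si](C(C)C)(C(C)C)C(C)C)c(O[Si](C(C)C)(C(C)C)C(C)C)cc1O[Si](C(C)C)(C(C)C)C(C)C
F12 | step 10 | 2-[2,4-bis(triisopropylsilyloxy)phenyl]-8-[(R)-2-(tert-butyldimethylsilyloxy)-3-methylbut-3-enyl]-3-(3-methylbut-2-enyl)-5,7-bis(triisopropylsilyloxy)-4H-chromen-4-one | C=C(C)[C@H](O[Si](C)(C)C(C)(C)C)Cc1c(O[Si](C(C)C)(C(C)C)C(C)C)cc(O[Si](C(C)C)(C(C)C)C(C)C)c2c(=O)c(CC=C(C)C)c(-c3ccc(O[Si](C(C)C)(C(C)C)C(C)C)cc3O[Si](C(C)C)(C(C)C)C(C)C)oc12
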